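Numbering: ring A is the benzo ring that carries the styryl group (C3a to C7a), fused to the dihydrofuran O1–C2–C3; ring C is the second dihydrobenzofuran (primed atoms), bonded through C5' to C3.
Cuts: the C4–vinyl bond (Heck); C7a–O1 and C3–C3a of ring A (aryne plus epoxide); the oxirane back to the central stilbene and its C5'–vinyl bond (second Heck); C2'–C3' of ring C (carbene C–H insertion) and the C3'–aryl bond (Grignard).
Enabling feature: O1, C2 with its 4-oxyphenyl group and C3 with the ring C aryl group are the three ring atoms of a trans-stilbene oxide, so O1–C2 and the C2 centre arrive already formed and only C7a/C3a of ring A have to be slipped between O1 and C3; the para ring oxygen O1' makes C3 the carbon that ionises.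
Forward order: ring C dihydrofuran, central stilbene and its epoxide, ring A dihydrofuran by aryne insertion, outer stilbene, global deprotection.
Stereochemistry: C3' from a chiral dirhodium catalyst and C2' by equilibration to trans; C2 from a Shi epoxidation and kept; C3 set trans to C2 in the insertion; both alkenes E from the Heck reactions.

Key step: step 14

Assumption: Rh2(R-PTAD)4, the dirhodium tetrakis[(R)-N-phthaloyl-1-adamantylglycinate] complex, is taken to give the 3R series in step 5; should the sense of induction be the reverse, Rh2(S-PTAD)4 is used and nothing else changes.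
Abbreviations: Piv = 2,2-dimethylpropanoyl; Ts = 4-methylphenylsulfonyl; Tf = trifluoromethylsulfonyl; ArC = (2R,3R)-7-(pivaloyloxy)-2-[4-(pivaloyloxy)phenyl]-3-[3,5-bis(pivaloyloxy)phenyl]-2,3-dihydro-1-benzofuran-5-yl, i.e. compound 12 with the bromine replaced by the point of attachment.

Step 1
Reactants: 1 5-bromo-2-hydroxy-3-methoxybenzaldehyde; 2 4-methoxybenzyl chloride
Product: 3 5-bromo-3-methoxy-2-[(4-methoxybenzyl)oxy]benzaldehyde
Conditions: K2CO3, n-Bu4NI (cat.), DMF, 60 °C
Reagents that add atoms: none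
Why: Williamson ether synthesis: the phenoxide of 1, acidified by the ortho-formyl group, is alkylated by the reactive benzylic chloride under iodide catalysis, which installs the O–CH2–aryl unit that later becomes O1'–C2' with its 4-oxyphenyl group.

Step 2
Reactants: 3 5-bromo-3-methoxy-2-[(4-methoxybenzyl)oxy]benzaldehyde; 4 1-bromo-3,5-dimethoxybenzene
Product: 6 [5-bromo-3-methoxy-2-(4-methoxybenzyloxy)phenyl](3,5-dimethoxyphenyl)methanol (racemic), via 3,5-dimethoxyphenylmagnesium bromide 5 (not isolated)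
Conditions: 4, Mg, THF, reflux; then 3, THF, 0 °C; aq. NH4Cl
Reagents that add atoms: none
Why: Grignard addition to the aldehyde, which is far faster than halogen–magnesium exchange at the aryl bromide of 3 at 0 °C; the new carbinol centre is formed without control and is erased by the next oxidation.

Step 3
Reactants: 6 [5-bromo-3-methoxy-2-(4-methoxybenzyloxy)phenyl](3,5-dimethoxyphenyl)methanol
Product: 7 [5-bromo-3-methoxy-2-(4-methoxybenzyloxy)phenyl](3,5-dimethoxyphenyl)methanone
Conditions: MnO2, CH2Cl2, rt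
Reagents that add atoms: none
Why: MnO2 oxidation of a doubly benzylic secondary alcohol to the diaryl ketone, mild enough to leave the 4-methoxybenzyl ether and the aryl bromide untouched.

Step 4
Reactants: 7 [5-bromo-3-methoxy-2-(4-methoxybenzyloxy)phenyl](3,5-dimethoxyphenyl)methanone
Product: 8 hydrazone of ketone 7 (E/Z mixture)
Conditions: N2H4·H2O, AcOH (cat.), EtOH, 80 °C
Reagents that add atoms: hydrazine (used as the hydrate), NN
Why: Hydrazone condensation of the ortho-alkoxybenzophenone with excess hydrazine under acid catalysis gives the N-unsubstituted hydrazone needed as diazo precursor; its C=N geometry is irrelevant.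

Step 5
Reactants: 8 hydrazone of ketone 7
Product: 10 (2S,3R)-5-bromo-3-(3,5-dimethoxyphenyl)-7-methoxy-2-(4-methoxyphenyl)-2,3-dihydro-1-benzofuran (cis), via diaryldiazomethane 9 (not isolated)
Conditions: MnO2, CH2Cl2, 0 °C, filtration; then Rh2(R-PTAD)4 (1 mol%), CH2Cl2, 0 °C
Reagents that add atoms: none
Why: Oxidation of the hydrazone to the diaryldiazomethane and dirhodium-catalysed intramolecular C–H insertion of the donor/donor carbene into the benzylic ether C–H (five-membered ring), a reaction established for 2-benzyloxybenzophenone hydrazones, in which the chiral carboxylate ligands should fix C3' as R and deliver the cis-2,3-diaryl isomer.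

Step 6
Reactants: 10 (2S,3R)-5-bromo-3-(3,5-dimethoxyphenyl)-7-methoxy-2-(4-methoxyphenyl)-2,3-dihydro-1-benzofuran
Product: 11 (2R,3R)-5-bromo-3-(3,5-dihydroxyphenyl)-2-(4-hydroxyphenyl)-2,3-dihydro-1-benzofuran-7-ol (trans)
Conditions: BBr3 (excess), CH2Cl2, −78 °C → rt; then ice, aq. NaHCO3
Reagents that add atoms: none
Why: BBr3 cleavage of the four aryl methyl ethers, during which the benzylic C2'–O1' bond ionises reversibly through the para-oxybenzylic cation (quinone methide on work-up) and should re-close to the thermodynamically preferred trans isomer, so that C2' is set by C3', which carries no leaving group and is untouched.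

Step 7
Reactants: 11 (2R,3R)-5-bromo-3-(3,5-dihydroxyphenyl)-2-(4-hydroxyphenyl)-2,3-dihydro-1-benzofuran-7-ol
Product: 12 (2R,3R)-5-bromo-2-[4-(pivaloyloxy)phenyl]-3-[3,5-bis(pivaloyloxy)phenyl]-2,3-dihydro-1-benzofuran-7-yl pivalate
Conditions: PivCl, pyridine, DMAP (cat.), CH2Cl2, 0 °C → rt
Reagents that add atoms: pivaloyl chloride, CC(C)(C)C(=O)Cl
Why: Acylation of all four phenols with nucleophilic catalysis; the hindered esters tolerate the later amine bases, pH 10.5 buffer, fluoride, hydrogenolysis and triflation and fall only to hydroxide at the end.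

Step 8
Reactants: 13 4-vinylphenyl acetate
Product: 15 4-vinylphenyl 4-methylbenzenesulfonate, via potassium 4-vinylphenoxide 14 (not isolated)
Conditions: KOH, H2O/THF, 0 °C; then TsCl, 0 °C → rt
Reagents that add atoms: 4-methylbenzenesulfonyl chloride, Cc1ccc(cc1)S(=O)(=O)Cl
Why: Saponification of the aryl acetate followed by Schotten–Baumann sulfonylation of the phenoxide in the same flask, which avoids isolating polymerisable 4-vinylphenol.

Step 9
Reactants: 12 ring C bromide tetrapivalate; 15 4-vinylphenyl 4-methylbenzenesulfonate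
Product: 16 4-[(E)-2-ArC-ethenyl]phenyl 4-methylbenzenesulfonate
Conditions: Pd(OAc)2 (5 mol%), P(o-tol)3, Et3N, DMF, 100 °C
Reagents that add atoms: none
Why: Mizoroki–Heck reaction of the aryl bromide with the styrene, in which syn insertion and syn β-hydride elimination give the E-stilbene while the aryl tosylate and the pivalates are inert to zerovalent palladium with this ligand.

Step 10
Reactants: 16 4-[(E)-2-ArC-ethenyl]phenyl 4-methylbenzenesulfonate
Product: 17 4-[(2R,3R)-3-ArC-oxiran-2-yl]phenyl 4-methylbenzenesulfonate (trans)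
Conditions: D-fructose-derived Shi ketone (30 mol%), Oxone (2KHSO5·KHSO4·K2SO4), K2CO3, n-Bu4NHSO4, MeCN/CH2(OMe)2/aq. Na2B4O7–Na2EDTA buffer (pH about 10.5), 0 °C
Reagents that add atoms: potassium peroxymonosulfate (the active salt of Oxone), [K+].[O-]S(=O)(=O)OO
Why: Shi asymmetric epoxidation of a trans-disubstituted alkene by the chiral dioxirane through the spiro transition state, the D-fructose-derived ketone giving the (R,R)-oxide as it does with trans-stilbene irrespective of the remote ring C centres, while the buffered basic medium protects the acid-labile para-alkoxyaryl epoxide.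

Step 11
Reactants: 18 3,5-bis(benzyloxy)phenol
Product: 19 3,5-bis(benzyloxy)phenyl N-isopropylcarbamate
Conditions: i-PrNCO, Et3N (cat.), CH2Cl2, rt
Reagents that add atoms: isopropyl isocyanate, CC(C)N=C=O
Why: Carbamoylation of the phenol by addition to the isocyanate installs a metalation-directing group that is later removable under mild base.

Step 12
Reactants: 19 3,5-bis(benzyloxy)phenyl N-isopropylcarbamate
Product: 23 3,5-bis(benzyloxy)-2-(trimethylsilyl)phenyl N-isopropylcarbamate, via N-silyl carbamate 20 (not isolated), via ortho-lithiated N-silyl carbamate 21 (not isolated), via C-silylated N-silyl carbamate 22 (not isolated)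
Conditions: TBSOTf, TMEDA, Et2O, 0 °C → rt; n-BuLi, TMEDA, −78 °C; TMSCl, −78 °C → rt; aq. NH4Cl
Reagents that add atoms: chlorotrimethylsilane, C[Si](C)(C)Cl
Why: Directed ortho-metalation of the carbamate after transient N-silylation; the two ortho positions are equivalent by symmetry and each lies between the carbamate and a benzyloxy group, so lithiation and trapping with TMSCl can give only the 2-silyl isomer, and the N–Si bond is hydrolysed on work-up.

Step 13
Reactants: 23 3,5-bis(benzyloxy)-2-(trimethylsilyl)phenyl N-isopropylcarbamate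
Product: 25 3,5-bis(benzyloxy)-2-(trimethylsilyl)phenyl trifluoromethanesulfonate, via 2-silylphenol 24 (not isolated)
Conditions: Et2NH, DBU, MeCN, 40 °C; then PhNTf2, rt
Reagents that add atoms: N-phenylbis(trifluoromethanesulfonimide), O=S(=O)(N(c1ccccc1)S(=O)(=O)C(F)(F)F)C(F)(F)F
Why: Base-induced E1cB cleavage of the N-monosubstituted carbamate (the isocyanate being scavenged by Et2NH) and triflation of the liberated phenoxide, the usual entry to Kobayashi-type ortho-silylaryl triflates.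

Step 14
Reactants: 17 4-[(2R,3R)-3-ArC-oxiran-2-yl]phenyl 4-methylbenzenesulfonate; 25 3,5-bis(benzyloxy)-2-(trimethylsilyl)phenyl trifluoromethanesulfonate
Product: 27 4-[(2S,3S)-4,6-bis(benzyloxy)-3-ArC-2,3-dihydro-1-benzofuran-2-yl]phenyl 4-methylbenzenesulfonate (trans), via 3,5-bis(benzyloxy)benzyne 26 (not isolated)
Conditions: CsF (3 equiv), MeCN/toluene, rt, slow addition of 25 (2 equiv) to 17
Reagents that add atoms: none
Why: Proposed new method: fluoride unmasks aryne 26, and the oxirane oxygen of 17 adds to the aryne terminus flanked by C–H (the later C7a), giving an aryl oxonium with an aryl anion on the neighbouring carbon (the later C3a); the strained oxonium opens at the ring C benzylic carbon and the anion bonds to it, so the aryne ends up inserted into the C3–O bond. The closest known reaction type is aryne σ-insertion into the benzylic C–O bond of monosubstituted aryl epoxides, which gives 3-aryl-2,3-dihydrobenzofurans. The ring A dihydrofuran closes by C3–C3a bond formation as a three-to-five ring expansion, the anion collapsing on the carbon held next to it (four-centre, front-side) or on the contact ion pair after C3–O ionisation, not by an exo or endo displacement along a chain. C2 keeps the configuration from the Shi epoxidation because its C–O bond never breaks, and C3 is set trans to the C2 aryl group, by retention in the front-side collapse of the trans-epoxide or, if the cation becomes free, by closure anti to that aryl group. Two selectivities are needed: oxygen attack at the aryne carbon not adjacent to an oxygenated carbon, secured by the inductive polarisation of a 3-alkoxyaryne that places the anion beside the benzyloxy carbon, and cleavage at C3 and not C2, secured by the para ring oxygen O1' of the ring C aryl group against the deactivating tosyloxy group on the C2 aryl group. Ring strain in both partners drives the step, and slow aryne generation at room temperature should hold back hydride shift in the oxonium.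

Step 15
Reactants: 27 4-[(2S,3S)-4,6-bis(benzyloxy)-3-ArC-2,3-dihydro-1-benzofuran-2-yl]phenyl 4-methylbenzenesulfonate
Product: 28 4-[(2S,3S)-4,6-dihydroxy-3-ArC-2,3-dihydro-1-benzofuran-2-yl]phenyl 4-methylbenzenesulfonate
Conditions: H2 (1 atm), Pd/C, EtOAc/THF, rt
Reagents that add atoms: none
Why: Catalytic hydrogenolysis of the two primary benzyl aryl ethers, much faster than cleavage of the secondary benzylic C2–O1 and C2'–O1' bonds whose aryl groups carry electron-withdrawing sulfonyloxy or acyloxy groups; esters and the sulfonate are inert.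

Step 16
Reactants: 28 4-[(2S,3S)-4,6-dihydroxy-3-ArC-2,3-dihydro-1-benzofuran-2-yl]phenyl 4-methylbenzenesulfonate
Product: 29 (2S,3S)-4-hydroxy-3-ArC-2-[4-(tosyloxy)phenyl]-2,3-dihydro-1-benzofuran-6-yl pivalate
Conditions: PivCl (1.0 equiv), pyridine, CH2Cl2, −40 °C
Reagents that add atoms: pivaloyl chloride, CC(C)(C)C(=O)Cl
Why: Sterically controlled mono-acylation: the C6 hydroxyl lies between two ring hydrogens, the C4 hydroxyl between C5–H and C3a with its diarylmethine C3, so the bulky acyl chloride at low temperature should esterify C6.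

Step 17
Reactants: 29 (2S,3S)-4-hydroxy-3-ArC-2-[4-(tosyloxy)phenyl]-2,3-dihydro-1-benzofuran-6-yl pivalate
Product: 30 (2S,3S)-3-ArC-2-[4-(tosyloxy)phenyl]-4-(trifluoromethylsulfonyloxy)-2,3-dihydro-1-benzofuran-6-yl pivalate
Conditions: Tf2O, pyridine, CH2Cl2, 0 °C
Reagents that add atoms: trifluoromethanesulfonic anhydride, O=S(=O)(OS(=O)(=O)C(F)(F)F)C(F)(F)F
Why: O-Triflation of the remaining hindered C4 phenol with the small, highly reactive anhydride gives the coupling handle.

Step 18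
Reactants: 30 ring A C4 triflate; 13 4-vinylphenyl acetate
Product: 31 (2S,3S)-4-[(E)-2-(4-acetoxyphenyl)ethenyl]-3-ArC-2-[4-(tosyloxy)phenyl]-2,3-dihydro-1-benzofuran-6-yl pivalate
Conditions: PdCl2(PPh3)2 (5 mol%), LiCl, Et3N, DMF, 100 °C
Reagents that add atoms: none
Why: Mizoroki–Heck reaction of an aryl triflate, with LiCl channelling the arylpalladium triflate into the neutral chloride pathway that gives linear E-stilbenes with styrenes; pivalates, acetate and the aryl tosylate are inert.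

Step 19
Reactants: 31 fully protected target
Product: 32 (2S,3S)-3-[(2R,3R)-3-(3,5-dihydroxyphenyl)-7-hydroxy-2-(4-hydroxyphenyl)-2,3-dihydro-1-benzofuran-5-yl]-2-(4-hydroxyphenyl)-4-[(E)-2-(4-hydroxyphenyl)ethenyl]-2,3-dihydro-1-benzofuran-6-ol (CNP0172909.1)
Conditions: KOH, MeOH/THF/H2O (degassed), 60 °C, argon; then aq. HCl to pH 5
Reagents that add atoms: none
Why: Global saponification of the five pivalates and the acetate together with hydroxide cleavage of the aryl tosylate at sulfur, basic conditions under which neither the stilbene nor the dihydrofurans ionise and no stereocentre is deprotonated.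

Compound list
1 | 5-bromo-2-hydroxy-3-methoxybenzaldehyde | COc1cc(Br)cc(C=O)c1O | starting material
2 | 4-methoxybenzyl chloride | COc1ccc(CCl)cc1 | starting material
3 | 5-bromo-3-methoxy-2-[(4-methoxybenzyl)oxy]benzaldehyde | COc1cc(Br)cc(C=O)c1OCc1ccc(OC)cc1 | intermediate
4 | 1-bromo-3,5-dimethoxybenzene | COc1cc(Br)cc(OC)c1 | starting material
5 | 3,5-dimethoxyphenylmagnesium bromide (not isolated) | COc1cc([Mg]Br)cc(OC)c1 | intermediate
6 | [5-bromo-3-methoxy-2-(4-methoxybenzyloxy)phenyl](3,5-dimethoxyphenyl)methanol, racemic | COc1cc(Br)cc(C(O)c2cc(OC)cc(OC)c2)c1OCc1ccc(OC)cc1 | intermediate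
7 | [5-bromo-3-methoxy-2-(4-methoxybenzyloxy)phenyl](3,5-dimethoxyphenyl)methanone | COc1cc(Br)cc(C(=O)c2cc(OC)cc(OC)c2)c1OCc1ccc(OC)cc1 | intermediate
8 | hydrazone of 7, E/Z mixture | COc1cc(Br)cc(C(=NN)c2cc(OC)cc(OC)c2)c1OCc1ccc(OC)cc1 | intermediate
9 | [5-bromo-3-methoxy-2-(4-methoxybenzyloxy)phenyl](3,5-dimethoxyphenyl)diazomethane (not isolated) | COc1cc(Br)cc(C(=[N+]=[N-])c2cc(OC)cc(OC)c2)c1OCc1ccc(OC)cc1 | intermediate
10 | (2S,3R)-5-bromo-3-(3,5-dimethoxyphenyl)-7-methoxy-2-(4-methoxyphenyl)-2,3-dihydro-1-benzofuran, cis | Brc1cc(OC)c2c(c1)[C@@H](c1cc(OC)cc(OC)c1)[C@@H](c1ccc(OC)cc1)O2 | intermediate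
11 | (2R,3R)-5-bromo-3-(3,5-dihydroxyphenyl)-2-(4-hydroxyphenyl)-2,3-dihydro-1-benzofuran-7-ol, trans | Brc1cc(O)c2c(c1)[C@@H](c1cc(O)cc(O)c1)[C@H](c1ccc(O)cc1)O2 | intermediate
12 | (2R,3R)-5-bromo-2-[4-(pivaloyloxy)phenyl]-3-[3,5-bis(pivaloyloxy)phenyl]-2,3-dihydro-1-benzofuran-7-yl pivalate | Brc1cc(OC(=O)C(C)(C)C)c2c(c1)[C@@H](c1cc(OC(=O)C(C)(C)C)cc(OC(=O)C(C)(C)C)c1)[C@H](c1ccc(OC(=O)C(C)(C)C)cc1)O2 | intermediate
13 | 4-vinylphenyl acetate | CC(=O)Oc1ccc(C=C)cc1 | starting material
14 | potassium 4-vinylphenoxide (not isolated) | [K+].[O-]c1ccc(C=C)cc1 | intermediate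
15 | 4-vinylphenyl 4-methylbenzenesulfonate | C=Cc1ccc(OS(=O)(=O)c2ccc(C)cc2)cc1 | intermediate
16 | 4-[(E)-2-ArC-ethenyl]phenyl 4-methylbenzenesulfonate | Cc1ccc(cc1)S(=O)(=O)Oc1ccc(/C=C/c2cc(OC(=O)C(C)(C)C)c3c(c2)[C@@H](c2cc(OC(=O)C(C)(C)C)cc(OC(=O)C(C)(C)C)c2)[C@H](c2ccc(OC(=O)C(C)(C)C)cc2)O3)cc1 | intermediate
17 | 4-[(2R,3R)-3-ArC-oxiran-2-yl]phenyl 4-methylbenzenesulfonate, trans | O1[C@H](c2cc(OC(=O)C(C)(C)C)c3c(c2)[C@@H](c2cc(OC(=O)C(C)(C)C)cc(OC(=O)C(C)(C)C)c2)[C@H](c2ccc(OC(=O)C(C)(C)C)cc2)O3)[C@H]1c1ccc(OS(=O)(=O)c2ccc(C)cc2)cc1 | intermediate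
18 | 3,5-bis(benzyloxy)phenol | Oc1cc(OCc2ccccc2)cc(OCc2ccccc2)c1 | starting material
19 | 3,5-bis(benzyloxy)phenyl N-isopropylcarbamate | CC(C)NC(=O)Oc1cc(OCc2ccccc2)cc(OCc2ccccc2)c1 | intermediate
20 | 3,5-bis(benzyloxy)phenyl N-(tert-butyldimethylsilyl)-N-isopropylcarbamate (not isolated) | CC(C)N([Si](C)(C)C(C)(C)C)C(=O)Oc1cc(OCc2ccccc2)cc(OCc2ccccc2)c1 | intermediate
21 | 2-lithio derivative of 20 (not isolated) | CC(C)N([Si](C)(C)C(C)(C)C)C(=O)Oc1cc(OCc2ccccc2)cc(OCc2ccccc2)c1[Li] | intermediate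
22 | 3,5-bis(benzyloxy)-2-(trimethylsilyl)phenyl N-(tert-butyldimethylsilyl)-N-isopropylcarbamate (not isolated) | CC(C)N([Si](C)(C)C(C)(C)C)C(=O)Oc1cc(OCc2ccccc2)cc(OCc2ccccc2)c1[Si](C)(C)C | intermediate
23 | 3,5-bis(benzyloxy)-2-(trimethylsilyl)phenyl N-isopropylcarbamate | CC(C)NC(=O)Oc1cc(OCc2ccccc2)cc(OCc2ccccc2)c1[Si](C)(C)C | intermediate
24 | 3,5-bis(benzyloxy)-2-(trimethylsilyl)phenol (not isolated) | Oc1cc(OCc2ccccc2)cc(OCc2ccccc2)c1[Si](C)(C)C | intermediate
25 | 3,5-bis(benzyloxy)-2-(trimethylsilyl)phenyl trifluoromethanesulfonate | FC(F)(F)S(=O)(=O)Oc1cc(OCc2ccccc2)cc(OCc2ccccc2)c1[Si](C)(C)C | intermediate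
26 | 3,5-bis(benzyloxy)benzyne (not isolated) | O(Cc1ccccc1)C1=CC(OCc2ccccc2)=CC#C1 | intermediate
27 | 4-[(2S,3S)-4,6-bis(benzyloxy)-3-ArC-2,3-dihydro-1-benzofuran-2-yl]phenyl 4-methylbenzenesulfonate, trans | O(Cc1ccccc1)c1cc(OCc3ccccc3)cc2c1[C@H](c1cc(OC(=O)C(C)(C)C)c3c(c1)[C@@H](c1cc(OC(=O)C(C)(C)C)cc(OC(=O)C(C)(C)C)c1)[C@H](c1ccc(OC(=O)C(C)(C)C)cc1)O3)[C@@H](c1ccc(OS(=O)(=O)c3ccc(C)cc3)cc1)O2 | intermediate
28 | 4-[(2S,3S)-4,6-dihydroxy-3-ArC-2,3-dihydro-1-benzofuran-2-yl]phenyl 4-methylbenzenesulfonate | Oc1cc(O)cc2c1[C@H](c1cc(OC(=O)C(C)(C)C)c3c(c1)[C@@H](c1cc(OC(=O)C(C)(C)C)cc(OC(=O)C(C)(C)C)c1)[C@H](c1ccc(OC(=O)C(C)(C)C)cc1)O3)[C@@H](c1ccc(OS(=O)(=O)c3ccc(C)cc3)cc1)O2 | intermediate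
29 | (2S,3S)-4-hydroxy-3-ArC-2-[4-(tosyloxy)phenyl]-2,3-dihydro-1-benzofuran-6-yl pivalate | Oc1cc(OC(=O)C(C)(C)C)cc2c1[C@H](c1cc(OC(=O)C(C)(C)C)c3c(c1)[C@@H](c1cc(OC(=O)C(C)(C)C)cc(OC(=O)C(C)(C)C)c1)[C@H](c1ccc(OC(=O)C(C)(C)C)cc1)O3)[C@@H](c1ccc(OS(=O)(=O)c3ccc(C)cc3)cc1)O2 | intermediate
30 | (2S,3S)-3-ArC-2-[4-(tosyloxy)phenyl]-4-(trifluoromethylsulfonyloxy)-2,3-dihydro-1-benzofuran-6-yl pivalate | FC(F)(F)S(=O)(=O)Oc1cc(OC(=O)C(C)(C)C)cc2c1[C@H](c1cc(OC(=O)C(C)(C)C)c3c(c1)[C@@H](c1cc(OC(=O)C(C)(C)C)cc(OC(=O)C(C)(C)C)c1)[C@H](c1ccc(OC(=O)C(C)(C)C)cc1)O3)[C@@H](c1ccc(OS(=O)(=O)c3ccc(C)cc3)cc1)O2 | intermediate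
31 | (2S,3S)-4-[(E)-2-(4-acetoxyphenyl)ethenyl]-3-ArC-2-[4-(tosyloxy)phenyl]-2,3-dihydro-1-benzofuran-6-yl pivalate | CC(=O)Oc1ccc(/C=C/c2cc(OC(=O)C(C)(C)C)cc3c2[C@H](c2cc(OC(=O)C(C)(C)C)c4c(c2)[C@@H](c2cc(OC(=O)C(C)(C)C)cc(OC(=O)C(C)(C)C)c2)[C@H](c2ccc(OC(=O)C(C)(C)C)cc2)O4)[C@@H](c2ccc(OS(=O)(=O)c5ccc(C)cc5)cc2)O3)cc1 | intermediate
32 | (2S,3S)-3-[(2R,3R)-3-(3,5-dihydroxyphenyl)-7-hydroxy-2-(4-hydroxyphenyl)-2,3-dihydro-1-benzofuran-5-yl]-2-(4-hydroxyphenyl)-4-[(E)-2-(4-hydroxyphenyl)ethenyl]-2,3-dihydro-1-benzofuran-6-ol | Oc1ccc(/C=C/c2cc(O)cc3c2[C@H](c2cc(O)c4c(c2)[C@@H](c2cc(O)cc(O)c2)[C@H](c2ccc(O)cc2)O4)[C@@H](c2ccc(O)cc2)O3)cc1 | target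

Total step count: 19.
Longest linear sequence: 15 steps (steps 1–7, 9, 10, 14–19, from 1 to 32).

Steps most likely to fail

Step 14. The hindered, weakly nucleophilic oxirane oxygen may fail to capture the aryne, or the oxonium may rearrange by hydride shift or lose the C3 configuration before the ring closes. The fallback uses known chemistry, sets out from stilbene 16 and returns at 27. Epoxidation of 16 with the enantiomeric (L-fructose-derived) Shi ketone should give the antipodal oxirane 4-[(2S,3S)-3-ArC-oxiran-2-yl]phenyl 4-methylbenzenesulfonate F1. Acid-promoted Friedel–Crafts opening of F1 by phenol 18 (BF3·OEt2, CH2Cl2, −78 °C), at the ring C benzylic carbon, ortho to the phenolic hydroxyl and with inversion, should give the phenol alcohol 4-[(1R,2S)-2-[2,4-bis(benzyloxy)-6-hydroxyphenyl]-1-hydroxy-2-ArC-ethyl]phenyl 4-methylbenzenesulfonate F2. Mitsunobu ring closure (PPh3, DIAD, THF) then forms O1–C2 with inversion at the carbinol and gives 27. Each centre is inverted once, which is why the antipodal oxirane is required.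

Step 16. Discrimination between the two ring A hydroxyls may be insufficient, giving the regioisomeric ester or the diester. The fallback sets out from carbamate 23 and returns at 29; it tells the two oxygens apart on the small aryne precursor, where the trimethylsilyl group shields one of them. Hydrogenolysis of 23 (H2, Pd/C, EtOAc) gives 3,5-dihydroxy-2-(trimethylsilyl)phenyl N-isopropylcarbamate F3. Pivaloylation (PivCl, pyridine, −20 °C) occurs at the hydroxyl remote from silicon and gives 3-hydroxy-5-(pivaloyloxy)-2-(trimethylsilyl)phenyl N-isopropylcarbamate F4. Benzylation of the remaining hydroxyl (BnBr, K2CO3, acetone) gives 3-(benzyloxy)-5-(pivaloyloxy)-2-(trimethylsilyl)phenyl N-isopropylcarbamate F5. Carbamate cleavage (Et2NH, DBU, MeCN) passes through 3-(benzyloxy)-5-(pivaloyloxy)-2-(trimethylsilyl)phenol F6, which is not isolated and is triflated with PhNTf2 to 3-(benzyloxy)-5-(pivaloyloxy)-2-(trimethylsilyl)phenyl trifluoromethanesulfonate F7. With CsF and oxirane 17 under the conditions of step 14, F7 releases 3-(benzyloxy)-5-(pivaloyloxy)benzyne F8, whose insertion gives (2S,3S)-4-(benzyloxy)-3-ArC-2-[4-(tosyloxy)phenyl]-2,3-dihydro-1-benzofuran-6-yl pivalate F9. Hydrogenolysis of its single benzyl ether (H2, Pd/C) gives 29.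

Step 18. Oxidative addition and alkene insertion at the hindered C4 triflate may be slow, with competing hydrolysis of the triflate or polymerisation of the styrene. The fallback sets out from 13 and 30 and returns at 31; it replaces the Heck reaction by a Suzuki–Miyaura coupling. Cross-metathesis of 13 with vinylboronic acid pinacol ester (second-generation Hoveyda–Grubbs catalyst, CH2Cl2, 40 °C) gives 4-[(E)-2-(4,4,5,5-tetramethyl-1,3,2-dioxaborolan-2-yl)ethenyl]phenyl acetate F10. Coupling of F10 with triflate 30 (Pd(OAc)2, SPhos, K3PO4, toluene, 80 °C) gives 31 with the E geometry carried over from the boronate.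

Further compounds
F1 | step 14 | 4-[(2S,3S)-3-ArC-oxiran-2-yl]phenyl 4-methylbenzenesulfonate, trans | O1[C@@H](c2cc(OC(=O)C(C)(C)C)c3c(c2)[C@@H](c2cc(OC(=O)C(C)(C)C)cc(OC(=O)C(C)(C)C)c2)[C@H](c2ccc(OC(=O)C(C)(C)C)cc2)O3)[C@@H]1c1ccc(OS(=O)(=O)c2ccc(C)cc2)cc1
F2 | step 14 | 4-[(1R,2S)-2-[2,4-bis(benzyloxy)-6-hydroxyphenyl]-1-hydroxy-2-ArC-ethyl]phenyl 4-methylbenzenesulfonate | O(Cc1ccccc1)c1cc(OCc3ccccc3)cc(O)c1[C@H](c1cc(OC(=O)C(C)(C)C)c3c(c1)[C@@H](c1cc(OC(=O)C(C)(C)C)cc(OC(=O)C(C)(C)C)c1)[C@H](c1ccc(OC(=O)C(C)(C)C)cc1)O3)[C@H](c1ccc(OS(=O)(=O)c3ccc(C)cc3)cc1)O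
F3 | step 16 | 3,5-dihydroxy-2-(trimethylsilyl)phenyl N-isopropylcarbamate | CC(C)NC(=O)Oc1cc(O)cc(O)c1[Si](C)(C)C
F4 | step 16 | 3-hydroxy-5-(pivaloyloxy)-2-(trimethylsilyl)phenyl N-isopropylcarbamate | CC(C)NC(=O)Oc1cc(OC(=O)C(C)(C)C)cc(O)c1[Si](C)(C)C
F5 | step 16 | 3-(benzyloxy)-5-(pivaloyloxy)-2-(trimethylsilyl)phenyl N-isopropylcarbamate | CC(C)NC(=O)Oc1cc(OC(=O)C(C)(C)C)cc(OCc2ccccc2)c1[Si](C)(C)C
F6 | step 16 | 3-(benzyloxy)-5-(pivaloyloxy)-2-(trimethylsilyl)phenol (not isolated) | Oc1cc(OC(=O)C(C)(C)C)cc(OCc2ccccc2)c1[Si](C)(C)C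
F7 | step 16 | 3-(benzyloxy)-5-(pivaloyloxy)-2-(trimethylsilyl)phenyl trifluoromethanesulfonate | FC(F)(F)S(=O)(=O)Oc1cc(OC(=O)C(C)(C)C)cc(OCc2ccccc2)c1[Si](C)(C)C
F8 | step 16 | 3-(benzyloxy)-5-(pivaloyloxy)benzyne (not isolated) | O(Cc1ccccc1)C1=CC(OC(=O)C(C)(C)C)=CC#C1
F9 | step 16 | (2S,3S)-4-(benzyloxy)-3-ArC-2-[4-(tosyloxy)phenyl]-2,3-dihydro-1-benzofuran-6-yl pivalate | O(Cc1ccccc1)c1cc(OC(=O)C(C)(C)C)cc2c1[C@H](c1cc(OC(=O)C(C)(C)C)c3c(c1)[C@@H](c1cc(OC(=O)C(C)(C)C)cc(OC(=O)C(C)(C)C)c1)[C@H](c1ccc(OC(=O)C(C)(C)C)cc1)O3)[C@@H](c1ccc(OS(=O)(=O)c3ccc(C)cc3)cc1)O2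
F10 | step 18 | 4-[(E)-2-(4,4,5,5-tetramethyl-1,3,2-dioxaborolan-2-yl)ethenyl]phenyl acetate | CC(=O)Oc1ccc(/C=C/B2OC(C)(C)C(C)(C)O2)cc1
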